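## Retrosynthetic overview

- **Numbering.** C1 (quaternary C–Me), C2, C3, C4 (CH–iPr), C5 (ring-fusion C–OH), C6, C7, C8 (=C–Me), C9 (=CH), C10 (CH–O-anisoyl). Ring A is the cycloheptene C1–C10–C9–C8–C7–C6–C5. Ring B is the cyclopentane C1–C5.
- **Feature the plan rests on.** Ring A carries oxygen at C5 and C10, the C8=C9 alkene with its C8 methyl, and saturated C6–C7. This is the pattern left when a 1-siloxy-3-methylbutadiene (C7–C10) joins an oxygenated three-carbon carbenoid (C6–C5–C1). C6–C7 and C1–C10 are therefore cut together by asymmetric cyclopropanation/Cope (formal [4+3]). Ring A is built first and fixes C10.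
- **C1.** C1 is made quaternary (C1–C2) by γ-allylation of the β-keto ester polyanion. C10–O is held as the free alkoxide so that it cannot be expelled. The C6 ester, which served as carbenoid acceptor and regiocontrol element, is then excised.
- **Ring B.** Ring B is closed last at C4–C5 by a copper hydride reductive aldol of the enone made by cross-metathesis. This sets C5–OH and C4 on a cis-fused bicycle. Acetyl → isopropenyl → isopropyl, desilylation and selective anisoylation at C10 finish the route.

Key step: step 4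

Assumption: the (S)-adamantylglycinate dirhodium catalyst is taken to give the (1R,2S)-cyclopropane; if the sense proves opposite, the equally available antipodal catalyst is used.

## Route

Step 1
Reactants: 1 methyl 3-oxopentanoate
Product: 2 methyl 2-diazo-3-oxopentanoate
Conditions: p-ABSA (1.1 equiv), Et3N, MeCN, 0 °C → rt
Reagents that add atoms: 4-acetamidobenzenesulfonyl azide (p-ABSA), CC(=O)Nc1ccc(cc1)S(=O)(=O)N=[N+]=[N-]
Why: Regitz diazo transfer to the doubly activated methylene of a β-keto ester is general and creates no stereocentre.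

Step 2
Reactants: 2 methyl 2-diazo-3-oxopentanoate
Product: 3 methyl (Z)-3-[(tert-butyldimethylsilyl)oxy]-2-diazopent-3-enoate
Conditions: TBSOTf (1.1 equiv), Et3N, CH2Cl2, 0 °C
Reagents that add atoms: tert-butyldimethylsilyl triflate, CC(C)(C)[Si](C)(C)OS(=O)(=O)C(F)(F)F
Why: Soft enolisation (silyl triflate/amine) can only remove a proton from the ethyl side, and allylic strain against the planar diazoester places the methyl trans to the diazo carbon, which is the Z enol ether.

Step 3
Reactants: 4 3-methylbut-2-enal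
Product: 5 (E)-tert-butyldimethyl[(3-methylbuta-1,3-dien-1-yl)oxy]silane
Conditions: TBSOTf (1.05 equiv), Et3N, Et2O, 0 °C → rt; distillation
Reagents that add atoms: tert-butyldimethylsilyl triflate, CC(C)(C)[Si](C)(C)OS(=O)(=O)C(F)(F)F
Why: Vinylogous soft enolisation (γ-deprotonation of the O-silylated enal in its preferred s-trans form) should give the E dienol ether, which is freed of Z isomer by distillation.

Step 4
Reactants: 3 methyl (Z)-3-[(tert-butyldimethylsilyl)oxy]-2-diazopent-3-enoate; 5 (E)-tert-butyldimethyl[(3-methylbuta-1,3-dien-1-yl)oxy]silane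
Product: 7 methyl (3S,4S)-2,4-bis[(tert-butyldimethylsilyl)oxy]-3,6-dimethylcyclohepta-1,5-diene-1-carboxylate (C1–Me cis to C10–O), via cis-divinylcyclopropane 6 (not isolated)
Conditions: Rh2(S-PTAD)4 (1 mol %), 5 (2 equiv), hexanes, 0 °C, slow addition of 3; then 50 °C
Reagents that add atoms: none
Why: Loss of N2 from 3 on the chiral dirhodium core gives a donor/acceptor carbenoid (carbene carbon C6) that adds to the terminal C7=C8 bond of 5, with C7 leading because the charge developing at C8 is stabilised through C9=C10–O, to give cis-divinylcyclopropane 6, which undergoes a [3,3] shift through the boat arrangement open only to the cis isomer, so that C6–C8 breaks, C1–C10 forms, and C5=C6 and C8=C9 appear. This is the established tandem cyclopropanation/Cope rearrangement (formal [4+3] cycloaddition) of 2-siloxyvinyldiazoacetates with dienes, including 1-oxygenated and 2-substituted dienes; the adamantylglycine-derived catalyst is chosen because it gives high induction when the vinyl group carries an internal siloxy substituent, and a methyl ester because it is inert to the carbenoid, whereas an alkenyl ester could be cyclopropanated intramolecularly. Ring A is closed by ring expansion: the intermolecular step makes C6–C7 and the sacrificial C6–C8 bond, and the sigmatropic step closes the seven-membered ring at C1–C10. C10 is controlled by the catalyst, which selects the carbenoid face and so fixes C6 and C8 of 6, together with the E geometry of 5, which holds the siloxy group outward in the boat, while C1 follows from the Z enol ether (methyl outward), so C1–Me and C10–O come out cis, although only C10 is carried to the target because C1 is re-set in step 6. The step needs site selectivity for C7=C8 over the enol-ether bond C9=C10 (secured by the inertness of trans-1,2-disubstituted alkenes to these bulky carbenoids and by the silyl group), placement of the oxyvinyl arm rather than the C8 methyl cis to the siloxyvinyl arm (the flat, charge-bearing arm lies on the donor side, away from the ester), and reaction at the carbene carbon rather than at the vinylogous terminus (secured by the terminal methyl and the hydrocarbon solvent). Geometrically pure 5 is needed because its Z isomer would deliver the opposite configuration at C10 once C1 is erased.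

Step 5
Reactants: 7 methyl (3S,4S)-2,4-bis[(tert-butyldimethylsilyl)oxy]-3,6-dimethylcyclohepta-1,5-diene-1-carboxylate
Product: 8 methyl (3S,4S)-4-hydroxy-3,6-dimethyl-2-oxocyclohept-5-ene-1-carboxylate (keto/enol and C6-epimer mixture)
Conditions: HF·pyridine, pyridine, THF, 0 °C → rt
Reagents that add atoms: none
Why: Buffered fluoride desilylation frees the β-keto ester and the C10 alcohol without generating a C1 enolate, so the β-hydroxy ketone should be neither dehydrated nor cleaved, and C10 is untouched.

Step 6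
Reactants: 8 methyl (3S,4S)-4-hydroxy-3,6-dimethyl-2-oxocyclohept-5-ene-1-carboxylate; 9 allyl bromide
Product: 11 methyl (3R,4S)-4-hydroxy-3,6-dimethyl-2-oxo-3-(prop-2-en-1-yl)cyclohept-5-ene-1-carboxylate (allyl trans to C10–OH; methyl cis to it), via trilithium polyanion 10 (not isolated)
Conditions: LDA (3.4 equiv), THF, −78 → −10 °C; 9 (1.05 equiv), −78 → −30 °C; AcOH, −78 °C
Reagents that add atoms: none
Why: This is a Huckin–Weiler γ-alkylation of a β-keto ester polyanion in which C10–O is a lithium alkoxide that cannot leave (a C10 silyl ether would be lost by β-elimination from the C1 carbanion), C1 is the last-formed and most nucleophilic site, and allyl bromide approaches anti to the solvated C10–OLi (Fráter–Seebach-type facial bias), which sets quaternary C1 with C2 trans and the methyl cis to C10–O.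

Step 7
Reactants: 11 methyl (3R,4S)-4-hydroxy-3,6-dimethyl-2-oxo-3-(prop-2-en-1-yl)cyclohept-5-ene-1-carboxylate
Product: 12 methyl (3R,4S)-2,4-bis[(tert-butyldimethylsilyl)oxy]-3,6-dimethyl-3-(prop-2-en-1-yl)cyclohepta-1,5-diene-1-carboxylate
Conditions: TBSOTf (2.6 equiv), Et3N, CH2Cl2, −78 → 0 °C
Reagents that add atoms: tert-butyldimethylsilyl triflate, CC(C)(C)[Si](C)(C)OS(=O)(=O)C(F)(F)F
Why: Silyl triflate/amine silylation caps the neopentyl C10 alcohol, which blocks retro-aldol cleavage of C1–C10 and later protonation of the copper enolate, and also silylates the β-keto ester enol, which is harmless because that group falls off in step 8.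

Step 8
Reactants: 12 methyl (3R,4S)-2,4-bis[(tert-butyldimethylsilyl)oxy]-3,6-dimethyl-3-(prop-2-en-1-yl)cyclohepta-1,5-diene-1-carboxylate
Product: 14 (2R,3S)-3-[(tert-butyldimethylsilyl)oxy]-2,5-dimethyl-2-(prop-2-en-1-yl)cyclohept-4-en-1-one, via beta-keto ester 13 (not isolated)
Conditions: LiCl (5 equiv), H2O (10 equiv), DMSO, 135 °C
Reagents that add atoms: none
Why: In hot wet DMSO the vinylogous silyl ester is hydrolysed and the methyl β-keto ester undergoes Krapcho dealkoxycarbonylation, and because C1 is now quaternary the C10 silyl ether can no longer be eliminated and no stereocentre is at risk.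

Step 9
Reactants: 14 (2R,3S)-3-[(tert-butyldimethylsilyl)oxy]-2,5-dimethyl-2-(prop-2-en-1-yl)cyclohept-4-en-1-one; 15 but-3-en-2-one (methyl vinyl ketone)
Product: 16 (2R,3S)-3-[(tert-butyldimethylsilyl)oxy]-2,5-dimethyl-2-[(E)-4-oxopent-2-en-1-yl]cyclohept-4-en-1-one
Conditions: Hoveyda–Grubbs II (5 mol %), 15 (4 equiv), CH2Cl2, 40 °C
Reagents that add atoms: none
Why: Olefin cross-metathesis of a terminal alkene with an electron-poor enone partner is E-selective, and the trisubstituted, unstrained ring alkene C8=C9 should stay out of the reaction.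

Step 10
Reactants: 16 (2R,3S)-3-[(tert-butyldimethylsilyl)oxy]-2,5-dimethyl-2-[(E)-4-oxopent-2-en-1-yl]cyclohept-4-en-1-one
Product: 18 1-[(3S,3aS,8S,8aR)-8-[(tert-butyldimethylsilyl)oxy]-3a-hydroxy-6,8a-dimethyl-1,2,3,3a,4,5,8,8a-octahydroazulen-3-yl]ethan-1-one, via copper(I) enolate 17 (not isolated)
Conditions: [(Ph3P)CuH]6 (0.4 equiv), toluene, −40 → 0 °C; aq NH4Cl
Reagents that add atoms: none
Why: In this copper hydride reductive aldol cyclisation of a keto-enone, hydride adds to C3 and the (Z)-copper enolate attacks the C5 ketone from the face that carries the C1 side chain, which makes ring B cis-fused (C5–OH cis to C1–Me), while the closed metal-bridged Zimmerman–Traxler transition state keeps the acetyl group and O5 on the same side, which sets C4 cis to the hydroxyl as the target requires.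

Step 11
Reactants: 18 1-[(3S,3aS,8S,8aR)-8-[(tert-butyldimethylsilyl)oxy]-3a-hydroxy-6,8a-dimethyl-1,2,3,3a,4,5,8,8a-octahydroazulen-3-yl]ethan-1-one
Product: 19 (3R,3aS,8S,8aR)-8-[(tert-butyldimethylsilyl)oxy]-6,8a-dimethyl-3-(prop-1-en-2-yl)-2,3,4,5,8,8a-hexahydroazulen-3a(1H)-ol
Conditions: Cp2TiMe2 (4 equiv), toluene, 70 °C, dark
Reagents that add atoms: dimethyltitanocene (Petasis reagent), [CH3-].[CH3-].[Ti+4].c1cc[cH-]c1.c1cc[cH-]c1
Why: Petasis methylenation uses a neutral titanium methylidene, so the β-hydroxy ketone is spared the retro-aldol opening and C4 epimerisation that a basic ylide would cause, and the excess reagent covers the free C5–OH.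

Step 12
Reactants: 19 (3R,3aS,8S,8aR)-8-[(tert-butyldimethylsilyl)oxy]-6,8a-dimethyl-3-(prop-1-en-2-yl)-2,3,4,5,8,8a-hexahydroazulen-3a(1H)-ol
Product: 20 (3R,3aS,8S,8aR)-8-[(tert-butyldimethylsilyl)oxy]-6,8a-dimethyl-3-(propan-2-yl)-2,3,4,5,8,8a-hexahydroazulen-3a(1H)-ol
Conditions: H2 (1 atm), RhCl(PPh3)3 (10 mol %), benzene–EtOH, rt
Reagents that add atoms: none
Why: Homogeneous hydrogenation with Wilkinson's catalyst discriminates by substitution, so the 1,1-disubstituted isopropenyl group is reduced while the trisubstituted, siloxy-flanked C8=C9 is left, and no stereocentre is formed.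

Step 13
Reactants: 20 (3R,3aS,8S,8aR)-8-[(tert-butyldimethylsilyl)oxy]-6,8a-dimethyl-3-(propan-2-yl)-2,3,4,5,8,8a-hexahydroazulen-3a(1H)-ol
Product: 21 (3R,3aS,8S,8aR)-6,8a-dimethyl-3-(propan-2-yl)-1,2,3,4,5,8-hexahydroazulene-3a,8(8aH)-diol
Conditions: TBAF, THF, rt → 45 °C
Reagents that add atoms: none
Why: Fluoride desilylation cleaves Si–O, not C–O, so C10 keeps its configuration, and nothing base-labile remains in the molecule.

Step 14
Reactants: 21 (3R,3aS,8S,8aR)-6,8a-dimethyl-3-(propan-2-yl)-1,2,3,4,5,8-hexahydroazulene-3a,8(8aH)-diol; 22 4-methoxybenzoyl chloride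
Product: 23 (3R,3aS,8S,8aR)-3a-hydroxy-6,8a-dimethyl-3-(propan-2-yl)-1,2,3,3a,4,5,8,8a-octahydroazulen-8-yl 4-methoxybenzoate (CNP0158828.1)
Conditions: 22 (1.5 equiv), DMAP, pyridine, CH2Cl2, rt → 40 °C
Reagents that add atoms: none
Why: DMAP-catalysed acylation takes the secondary allylic C10–OH with retention and leaves the tertiary C5–OH, which is inert under these conditions.

## Compound list

1 | methyl 3-oxopentanoate | CCC(=O)CC(=O)OC | starting material
2 | methyl 2-diazo-3-oxopentanoate | CCC(=O)C(=[N+]=[N-])C(=O)OC | intermediate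
3 | methyl (Z)-3-[(tert-butyldimethylsilyl)oxy]-2-diazopent-3-enoate | C/C=C(\O[Si](C)(C)C(C)(C)C)C(=[N+]=[N-])C(=O)OC | intermediate
4 | 3-methylbut-2-enal | CC(C)=CC=O | starting material
5 | (E)-tert-butyldimethyl[(3-methylbuta-1,3-dien-1-yl)oxy]silane | C=C(C)/C=C/O[Si](C)(C)C(C)(C)C | intermediate
6 | methyl (1R,2S)-1-[(Z)-1-(TBSO)prop-1-en-1-yl]-2-[(E)-2-(TBSO)ethenyl]-2-methylcyclopropane-1-carboxylate (alkenyl arms cis) | COC(=O)[C@]1(/C(O[Si](C)(C)C(C)(C)C)=C/C)C[C@@]1(C)/C=C/O[Si](C)(C)C(C)(C)C | intermediate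
7 | methyl (3S,4S)-2,4-bis[(tert-butyldimethylsilyl)oxy]-3,6-dimethylcyclohepta-1,5-diene-1-carboxylate | COC(=O)C1=C(O[Si](C)(C)C(C)(C)C)[C@@H](C)[C@@H](O[Si](C)(C)C(C)(C)C)C=C(C)C1 | intermediate
8 | methyl (3S,4S)-4-hydroxy-3,6-dimethyl-2-oxocyclohept-5-ene-1-carboxylate | COC(=O)C1CC(C)=C[C@H](O)[C@H](C)C1=O | intermediate
9 | allyl bromide | C=CCBr | starting material
10 | trilithium polyanion of 8 (C10 alkoxide, C5/C1 and C6/ester enolates) | [Li+].[Li+].[Li+].COC([O-])=C1CC(C)=C[C@H]([O-])C(C)=C1[O-] | intermediate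
11 | methyl (3R,4S)-4-hydroxy-3,6-dimethyl-2-oxo-3-(prop-2-en-1-yl)cyclohept-5-ene-1-carboxylate | COC(=O)C1CC(C)=C[C@H](O)[C@@](C)(CC=C)C1=O | intermediate
12 | methyl (3R,4S)-2,4-bis[(tert-butyldimethylsilyl)oxy]-3,6-dimethyl-3-(prop-2-en-1-yl)cyclohepta-1,5-diene-1-carboxylate | COC(=O)C1=C(O[Si](C)(C)C(C)(C)C)[C@](C)(CC=C)[C@@H](O[Si](C)(C)C(C)(C)C)C=C(C)C1 | intermediate
13 | methyl (3R,4S)-4-[(tert-butyldimethylsilyl)oxy]-3,6-dimethyl-2-oxo-3-(prop-2-en-1-yl)cyclohept-5-ene-1-carboxylate | COC(=O)C1CC(C)=C[C@H](O[Si](C)(C)C(C)(C)C)[C@@](C)(CC=C)C1=O | intermediate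
14 | (2R,3S)-3-[(tert-butyldimethylsilyl)oxy]-2,5-dimethyl-2-(prop-2-en-1-yl)cyclohept-4-en-1-one | CC(C)(C)[Si](C)(C)O[C@H]1C=C(C)CCC(=O)[C@]1(C)CC=C | intermediate
15 | but-3-en-2-one | C=CC(C)=O | starting material
16 | (2R,3S)-3-[(tert-butyldimethylsilyl)oxy]-2,5-dimethyl-2-[(E)-4-oxopent-2-en-1-yl]cyclohept-4-en-1-one | CC(C)(C)[Si](C)(C)O[C@H]1C=C(C)CCC(=O)[C@]1(C)C/C=C/C(C)=O | intermediate
17 | copper(I) (Z)-enolate from conjugate reduction of 16 (phosphine ligands omitted) | CC(C)(C)[Si](C)(C)O[C@H]1C=C(C)CCC(=O)[C@]1(C)CC\C=C(\C)O[Cu] | intermediate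
18 | 1-[(3S,3aS,8S,8aR)-8-[(tert-butyldimethylsilyl)oxy]-3a-hydroxy-6,8a-dimethyl-1,2,3,3a,4,5,8,8a-octahydroazulen-3-yl]ethan-1-one | CC(C)(C)[Si](C)(C)O[C@H]1C=C(C)CC[C@]2(O)[C@@H](C(C)=O)CC[C@]12C | intermediate
19 | (3R,3aS,8S,8aR)-8-[(tert-butyldimethylsilyl)oxy]-6,8a-dimethyl-3-(prop-1-en-2-yl)-2,3,4,5,8,8a-hexahydroazulen-3a(1H)-ol | CC(C)(C)[Si](C)(C)O[C@H]1C=C(C)CC[C@]2(O)[C@@H](C(C)=C)CC[C@]12C | intermediate
20 | (3R,3aS,8S,8aR)-8-[(tert-butyldimethylsilyl)oxy]-6,8a-dimethyl-3-(propan-2-yl)-2,3,4,5,8,8a-hexahydroazulen-3a(1H)-ol | CC(C)(C)[Si](C)(C)O[C@H]1C=C(C)CC[C@]2(O)[C@@H](C(C)C)CC[C@]12C | intermediate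
21 | (3R,3aS,8S,8aR)-6,8a-dimethyl-3-(propan-2-yl)-1,2,3,4,5,8-hexahydroazulene-3a,8(8aH)-diol | O[C@H]1C=C(C)CC[C@]2(O)[C@@H](C(C)C)CC[C@]12C | intermediate
22 | 4-methoxybenzoyl chloride | COc1ccc(C(Cl)=O)cc1 | starting material
23 | (3R,3aS,8S,8aR)-3a-hydroxy-6,8a-dimethyl-3-(propan-2-yl)-1,2,3,3a,4,5,8,8a-octahydroazulen-8-yl 4-methoxybenzoate | COc1ccc(C(=O)O[C@H]2C=C(C)CC[C@]3(O)[C@@H](C(C)C)CC[C@]23C)cc1 | target

## Step count and risks

Total step count: 14. Longest linear sequence: 13 (steps 1, 2 and 4–14; step 3 is the side branch).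

Steps most likely to fail:

1. **Step 6.** The third deprotonation, at a tertiary C1–H next to a lithium alkoxide, may stay incomplete, or the polyanion may aggregate. Alkylation would then drift to C6 or to oxygen, and the facial bias at C1 may be weaker than expected.
   - The fallback is a pericyclic relay that never forms a C1 carbanion, and it sets out from 8.
   - Tsuji–Trost allylation of 8 (Pd(PPh3)4, allyl methyl carbonate, THF, rt) occurs at the stabilised C6 position, on the face away from the C1 methyl and the C10 hydroxyl. It gives methyl (1R,3S,4S)-4-hydroxy-3,6-dimethyl-2-oxo-1-(prop-2-en-1-yl)cyclohept-5-ene-1-carboxylate F1.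
   - TBSOTf/Et3N can now enolise only toward C1. It gives the 1,5-diene methyl (1R,4S)-2,4-bis[(tert-butyldimethylsilyl)oxy]-3,6-dimethyl-1-(prop-2-en-1-yl)cyclohepta-2,5-diene-1-carboxylate F2.
   - Heating (toluene, sealed tube, about 170 °C) should move the allyl group suprafacially from C6 to C1 by a Cope rearrangement. The driving force is restored conjugation of the enol ether with the ester. This comes back to the route at 12.

2. **Step 4.** Enantioface discrimination on a 1,1-disubstituted, strongly polarised alkene may be insufficient, and part of the carbenoid may be lost to attack at its vinylogous terminus.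
   - The fallback separates ring construction from the source of chirality, and it sets out from 3 and 5.
   - The same annulation with achiral Rh2(octanoate)4 gives 7 together with its antipode, methyl (3R,4R)-2,4-bis[(tert-butyldimethylsilyl)oxy]-3,6-dimethylcyclohepta-1,5-diene-1-carboxylate F3.
   - HF·pyridine then gives 8 together with methyl (3R,4R)-4-hydroxy-3,6-dimethyl-2-oxocyclohept-5-ene-1-carboxylate F4.
   - Lipase-catalysed kinetic resolution (immobilised Candida antarctica lipase B, vinyl acetate, MTBE) should, by the Kazlauskas rule, acetylate the (4R)-alcohol to methyl (3R,4R)-4-acetoxy-3,6-dimethyl-2-oxocyclohept-5-ene-1-carboxylate F5.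
   - The (4S)-alcohol is left behind and is separated. This comes back to the route at 8.

3. **Step 10.** The copper enolate may be quenched or may persist without closing onto the hindered, α-quaternary C5 ketone, or the closure may show imperfect control at C4.
   - The fallback replaces the kinetic metal-enolate closure by a two-stage thermodynamic aldol, and it sets out from 16.
   - Hydrogenation of the enone C=C (H2, RhCl(PPh3)3, benzene) gives (2R,3S)-3-[(tert-butyldimethylsilyl)oxy]-2,5-dimethyl-2-(4-oxopentyl)cyclohept-4-en-1-one F6.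
   - Catalytic KOt-Bu in t-BuOH/THF at 0 °C closes the five-membered ring reversibly.
   - C4 remains epimerisable, so the acetyl group should settle on the convex face, hydrogen-bonded and cis to C5–OH. This comes back to the route at 18.

## Further compounds

F1 | step 6 | methyl (1R,3S,4S)-4-hydroxy-3,6-dimethyl-2-oxo-1-(prop-2-en-1-yl)cyclohept-5-ene-1-carboxylate | COC(=O)[C@]1(CC=C)CC(C)=C[C@H](O)[C@H](C)C1=O
F2 | step 6 | methyl (1R,4S)-2,4-bis[(tert-butyldimethylsilyl)oxy]-3,6-dimethyl-1-(prop-2-en-1-yl)cyclohepta-2,5-diene-1-carboxylate | COC(=O)[C@]1(CC=C)CC(C)=C[C@H](O[Si](C)(C)C(C)(C)C)C(C)=C1O[Si](C)(C)C(C)(C)C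
F3 | step 4 | methyl (3R,4R)-2,4-bis[(tert-butyldimethylsilyl)oxy]-3,6-dimethylcyclohepta-1,5-diene-1-carboxylate | COC(=O)C1=C(O[Si](C)(C)C(C)(C)C)[C@H](C)[C@H](O[Si](C)(C)C(C)(C)C)C=C(C)C1
F4 | step 4 | methyl (3R,4R)-4-hydroxy-3,6-dimethyl-2-oxocyclohept-5-ene-1-carboxylate | COC(=O)C1CC(C)=C[C@@H](O)[C@@H](C)C1=O
F5 | step 4 | methyl (3R,4R)-4-acetoxy-3,6-dimethyl-2-oxocyclohept-5-ene-1-carboxylate | COC(=O)C1CC(C)=C[C@@H](OC(C)=O)[C@@H](C)C1=O
F6 | step 10 | (2R,3S)-3-[(tert-butyldimethylsilyl)oxy]-2,5-dimethyl-2-(4-oxopentyl)cyclohept-4-en-1-one | CC(C)(C)[Si](C)(C)O[C@H]1C=C(C)CCC(=O)[C@]1(C)CCCC(C)=O
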